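**Plan**

- Retrosynthetic cuts: the coumarate ester C–O bond and both silyl ethers; the pyranone at O1–C2 and C4–C5 (back to a terminal epoxide and ethyl propiolate); the oxolane C3–C4 bond (as a C3=C4 alkene); the ether O–C2 bond.
- Enabling feature: in the cis-2,5-disubstituted oxolane the C3–C4 ethano unit lies between C2 and C5, and each of these carries the ring oxygen and an oxygenated side-chain carbon. Cutting C3–C4 therefore leaves an ether of two threo α-oxygenated vinyl carbinols of opposite sense.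
- Forward order: the two carbinols are joined by a stereoretentive allylic etherification, then the oxolane is closed by ring-closing metathesis and saturated, with the C3=C4 alkene as a temporary oxidation level. The pyranone follows by epoxide alkynylation, cis-semihydrogenation and lactonisation. The Z-coumarate comes last, from an aryl propiolate.
- Stereochemistry: (S)-O-benzyl-lactaldehyde (bought) relays to oxolane C2 by chelation control. C2-symmetric (3R,4R)-hexa-1,5-diene-3,4-diol (bought) supplies oxolane C5 and the carbinol carbon. A matched Sharpless epoxidation sets pyranone C6 and removes the one alkene that could mis-cyclise.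

Key step: step 6

Assumption: (3R,4R)-hexa-1,5-diene-3,4-diol is treated as a purchasable building block (it is otherwise reached in three known steps from D-mannitol).

**Route**

Step 1
Reactants: 1 (2S)-2-(benzyloxy)propanal
Product: 2 (3S,4S)-4-(benzyloxy)pent-1-en-3-ol
Conditions: MgBr2·OEt2, CH2Cl2, −78 °C; then CH2=CHMgBr (THF), −78 °C; aq. NH4Cl
Reagents that add atoms: vinylmagnesium bromide, C=C[Mg]Br
Why: Chelation-controlled Grignard addition (Cram chelate model): magnesium bridges the aldehyde and benzyloxy oxygens, so the vinyl group should add to the face opposite the methyl group and set C3 as S, syn to the C4 ether.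

Step 2
Reactants: 2 (3S,4S)-4-(benzyloxy)pent-1-en-3-ol
Product: 3 (3S,4S)-4-(benzyloxy)pent-1-en-3-yl methyl carbonate
Conditions: ClCO2Me, pyridine, DMAP (cat.), CH2Cl2, 0 °C
Reagents that add atoms: methyl chloroformate, COC(=O)Cl
Why: Plain O-acylation of the secondary alcohol to the allylic carbonate; no stereocentre is touched.

Step 3
Reactants: 3 (3S,4S)-4-(benzyloxy)pent-1-en-3-yl methyl carbonate; 4 (3R,4R)-hexa-1,5-diene-3,4-diol
Product: 6 (3R,4R)-4-{[(3S,4S)-4-(benzyloxy)pent-1-en-3-yl]oxy}hexa-1,5-dien-3-ol, via copper alkoxide of the diol 5 (not isolated)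
Conditions: 4 (2.5 equiv), LiN(SiMe3)2 (2.5 equiv), THF, 0 °C; CuI (2.5 equiv), rt; then 3, RhCl(PPh3)3 (10 mol%), P(OMe)3 (40 mol%), THF, 0 °C to rt
Reagents that add atoms: none
Why: Rhodium-catalysed allylic etherification with a copper alkoxide: ionisation of the branched carbonate and attack of the alkoxide on the configurationally stable rhodium enyl species each invert, so substitution should occur at the carbon that bore the carbonate with net retention (S), and because the diol is C2-symmetric and in excess either hydroxyl gives the same mono-ether.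

Step 4
Reactants: 6 (3R,4R)-4-{[(3S,4S)-4-(benzyloxy)pent-1-en-3-yl]oxy}hexa-1,5-dien-3-ol
Product: 7 (1S,2R)-2-{[(3S,4S)-4-(benzyloxy)pent-1-en-3-yl]oxy}-1-[(2R)-oxiran-2-yl]but-3-en-1-ol
Conditions: Ti(OiPr)4 (0.5 equiv), diisopropyl L-(+)-tartrate (0.6 equiv), t-BuOOH (2 equiv), 4 Å molecular sieves, CH2Cl2, −20 °C
Reagents that add atoms: tert-butyl hydroperoxide, CC(C)(C)OO
Why: Sharpless asymmetric epoxidation: only the vinyl group of the free allylic alcohol is epoxidised (delivery from the titanium alkoxide), and for this carbinol configuration the L-tartrate is the matched ligand, so reagent and substrate control together should give the erythro epoxy alcohol with the new oxirane carbon R.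

Step 5
Reactants: 7 (1S,2R)-2-{[(3S,4S)-4-(benzyloxy)pent-1-en-3-yl]oxy}-1-[(2R)-oxiran-2-yl]but-3-en-1-ol
Product: 8 {[(1S,2R)-2-{[(3S,4S)-4-(benzyloxy)pent-1-en-3-yl]oxy}-1-[(2R)-oxiran-2-yl]but-3-en-1-yl]oxy}(tert-butyl)dimethylsilane
Conditions: TBSOTf, 2,6-lutidine, CH2Cl2, −78 °C
Reagents that add atoms: tert-butyldimethylsilyl trifluoromethanesulfonate, CC(C)(C)[Si](C)(C)OS(=O)(=O)C(F)(F)F
Why: Silylation of the hindered secondary alcohol under buffered low-temperature conditions that should leave the epoxide closed; the silyl ether blocks Payne rearrangement in step 8 and acylation in step 12.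

Step 6
Reactants: 8 {[(1S,2R)-2-{[(3S,4S)-4-(benzyloxy)pent-1-en-3-yl]oxy}-1-[(2R)-oxiran-2-yl]but-3-en-1-yl]oxy}(tert-butyl)dimethylsilane
Product: 9 tert-butyl{(S)-[(2R,5S)-5-[(1S)-1-(benzyloxy)ethyl]-2,5-dihydrofuran-2-yl][(2R)-oxiran-2-yl]methoxy}dimethylsilane
Conditions: second-generation Grubbs catalyst (5 mol%), 1,4-benzoquinone (10 mol%), CH2Cl2 (5 mM), 40 °C
Reagents that add atoms: none
Why: Ring-closing olefin metathesis: the ruthenium alkylidene exchanges onto one terminal vinyl group, adds intramolecularly to the other through a ruthenacyclobutane and cycloreverts, releasing ethylene and forming the C3=C4 bond of the five-membered ring. The closest known reaction type is the ring-closing metathesis of α,α'-disubstituted bis-allylic ethers to 2,5-dihydrofurans. The ring closes as a five-membered ring from a 1,6-diene with both alkene carbons ending up endocyclic, so the new double bond is necessarily cis. No stereocentre is formed; the cis relation of C2 and C5 is carried in from the two ether carbons fixed in steps 1 and 3. The step needs cyclisation to win over oligomerisation and over migration of the double bond towards the ring oxygen, which the five-ring size, high dilution and the hydride-trapping benzoquinone should secure, and the third vinyl group that could have closed a six-membered ring was already converted to the epoxide in step 4. Epoxide, silyl ether and benzyl ether are inert to the catalyst.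

Step 7
Reactants: 9 tert-butyl{(S)-[(2R,5S)-5-[(1S)-1-(benzyloxy)ethyl]-2,5-dihydrofuran-2-yl][(2R)-oxiran-2-yl]methoxy}dimethylsilane
Product: 10 (1S)-1-[(2S,5R)-5-{(S)-[(tert-butyldimethylsilyl)oxy][(2R)-oxiran-2-yl]methyl}oxolan-2-yl]ethan-1-ol
Conditions: H2 (1 atm), 10% Pd/C, EtOAc, rt
Reagents that add atoms: none
Why: Heterogeneous hydrogenation saturates the ring alkene and hydrogenolysis removes the benzyl ether in the same operation, while the aliphatic terminal epoxide and the silyl ether should survive the neutral conditions; no stereocentre changes.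

Step 8
Reactants: 10 (1S)-1-[(2S,5R)-5-{(S)-[(tert-butyldimethylsilyl)oxy][(2R)-oxiran-2-yl]methyl}oxolan-2-yl]ethan-1-ol
Product: 11 ethyl (5R,6R)-6-[(tert-butyldimethylsilyl)oxy]-5-hydroxy-6-[(2R,5S)-5-[(1S)-1-hydroxyethyl]oxolan-2-yl]hex-2-ynoate
Conditions: ethyl propiolate (3.5 equiv), n-BuLi (3.3 equiv), THF, −78 °C; BF3·OEt2 (3 equiv); then 10, −78 °C; aq. NH4Cl
Reagents that add atoms: ethyl propiolate, C#CC(=O)OCC
Why: Yamaguchi–Hirao alkynylation: the BF3-activated terminal epoxide should be opened at its CH2 carbon by the lithium acetylide, leaving the oxirane stereocentre untouched, with the free hydroxyl merely consuming one equivalent of acetylide.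

Step 9
Reactants: 11 ethyl (5R,6R)-6-[(tert-butyldimethylsilyl)oxy]-5-hydroxy-6-[(2R,5S)-5-[(1S)-1-hydroxyethyl]oxolan-2-yl]hex-2-ynoate
Product: 13 (6R)-6-{(S)-[(tert-butyldimethylsilyl)oxy][(2R,5S)-5-[(1S)-1-hydroxyethyl]oxolan-2-yl]methyl}-5,6-dihydro-2H-pyran-2-one, via Z-hydroxy enoate 12 (not isolated)
Conditions: H2 (1 atm), Pd/CaCO3 poisoned with Pb(OAc)2 (Lindlar catalyst), quinoline, EtOAc, rt; then PPTS (cat.), toluene, 60 °C
Reagents that add atoms: none
Why: Lindlar cis-semihydrogenation gives the Z-enoate, whose δ-hydroxyl should close the six-membered lactone with loss of ethanol, while the hydroxyethyl alcohol is too remote to compete.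

Step 10
Reactants: 14 4-[(tert-butyldimethylsilyl)oxy]benzaldehyde
Product: 15 tert-butyl[4-(2,2-dibromoethenyl)phenoxy]dimethylsilane
Conditions: CBr4, PPh3, CH2Cl2, 0 °C
Reagents that add atoms: carbon tetrabromide, BrC(Br)(Br)Br
Why: First stage of the Corey–Fuchs sequence (Wittig-type dibromomethylenation of the aldehyde), compatible with the aryl silyl ether.

Step 11
Reactants: 15 tert-butyl[4-(2,2-dibromoethenyl)phenoxy]dimethylsilane
Product: 17 3-{4-[(tert-butyldimethylsilyl)oxy]phenyl}prop-2-ynoic acid, via lithium arylacetylide 16 (not isolated)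
Conditions: n-BuLi (2.2 equiv), THF, −78 °C; then CO2, −78 °C to 0 °C; cold dilute HCl to pH 3
Reagents that add atoms: carbon dioxide, O=C=O
Why: Second stage of the Corey–Fuchs sequence (bromine–lithium exchange and Fritsch–Buttenberg–Wiechell rearrangement to the lithium acetylide), which is trapped by carboxylation.

Step 12
Reactants: 13 (6R)-6-{(S)-[(tert-butyldimethylsilyl)oxy][(2R,5S)-5-[(1S)-1-hydroxyethyl]oxolan-2-yl]methyl}-5,6-dihydro-2H-pyran-2-one; 17 3-{4-[(tert-butyldimethylsilyl)oxy]phenyl}prop-2-ynoic acid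
Product: 18 (1S)-1-[(2S,5R)-5-{(S)-[(tert-butyldimethylsilyl)oxy][(2R)-6-oxo-3,6-dihydro-2H-pyran-2-yl]methyl}oxolan-2-yl]ethyl 3-{4-[(tert-butyldimethylsilyl)oxy]phenyl}prop-2-ynoate
Conditions: DCC, DMAP (cat.), CH2Cl2, 0 °C to rt
Reagents that add atoms: none
Why: Steglich esterification of the only free hydroxyl; acylation proceeds with retention at the carbinol carbon and the alkynoate carries no alkene geometry that could be lost.

Step 13
Reactants: 18 (1S)-1-[(2S,5R)-5-{(S)-[(tert-butyldimethylsilyl)oxy][(2R)-6-oxo-3,6-dihydro-2H-pyran-2-yl]methyl}oxolan-2-yl]ethyl 3-{4-[(tert-butyldimethylsilyl)oxy]phenyl}prop-2-ynoate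
Product: 19 (1S)-1-[(2S,5R)-5-{(S)-[(tert-butyldimethylsilyl)oxy][(2R)-6-oxo-3,6-dihydro-2H-pyran-2-yl]methyl}oxolan-2-yl]ethyl (2Z)-3-{4-[(tert-butyldimethylsilyl)oxy]phenyl}prop-2-enoate
Conditions: H2 (1 atm), Pd/CaCO3 poisoned with Pb(OAc)2 (Lindlar catalyst), quinoline, EtOAc, rt, dark
Reagents that add atoms: none
Why: Lindlar semihydrogenation delivers both hydrogens to one face of the alkyne and should give the Z-cinnamate, with the lactone alkene left alone as in step 9.

Step 14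
Reactants: 19 (1S)-1-[(2S,5R)-5-{(S)-[(tert-butyldimethylsilyl)oxy][(2R)-6-oxo-3,6-dihydro-2H-pyran-2-yl]methyl}oxolan-2-yl]ethyl (2Z)-3-{4-[(tert-butyldimethylsilyl)oxy]phenyl}prop-2-enoate
Product: 20 (1S)-1-[(2S,5R)-5-{(S)-hydroxy[(2R)-6-oxo-3,6-dihydro-2H-pyran-2-yl]methyl}oxolan-2-yl]ethyl (2Z)-3-(4-hydroxyphenyl)prop-2-enoate
Conditions: HF·pyridine, pyridine, THF, 0 °C to rt, dark
Reagents that add atoms: none
Why: Fluoride-mediated cleavage of the aryl and the secondary alkyl silyl ethers under non-basic conditions, which should avoid Z to E isomerisation, acyl migration and lactone opening.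

**Compound list**

1 | (2S)-2-(benzyloxy)propanal | C[C@H](OCc1ccccc1)C=O | starting material
2 | (3S,4S)-4-(benzyloxy)pent-1-en-3-ol | C[C@H](OCc1ccccc1)[C@@H](O)C=C | intermediate
3 | (3S,4S)-4-(benzyloxy)pent-1-en-3-yl methyl carbonate | C[C@H](OCc1ccccc1)[C@@H](OC(=O)OC)C=C | intermediate
4 | (3R,4R)-hexa-1,5-diene-3,4-diol | C=C[C@@H](O)[C@H](O)C=C | starting material
5 | copper alkoxide of (3R,4R)-hexa-1,5-diene-3,4-diol (not isolated) | C=C[C@@H](O[Cu])[C@H](O)C=C | intermediate
6 | (3R,4R)-4-{[(3S,4S)-4-(benzyloxy)pent-1-en-3-yl]oxy}hexa-1,5-dien-3-ol | C[C@H](OCc1ccccc1)[C@H](C=C)O[C@H](C=C)[C@H](O)C=C | intermediate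
7 | (1S,2R)-2-{[(3S,4S)-4-(benzyloxy)pent-1-en-3-yl]oxy}-1-[(2R)-oxiran-2-yl]but-3-en-1-ol | C[C@H](OCc1ccccc1)[C@H](C=C)O[C@H](C=C)[C@H](O)[C@H]1CO1 | intermediate
8 | {[(1S,2R)-2-{[(3S,4S)-4-(benzyloxy)pent-1-en-3-yl]oxy}-1-[(2R)-oxiran-2-yl]but-3-en-1-yl]oxy}(tert-butyl)dimethylsilane | C[C@H](OCc1ccccc1)[C@H](C=C)O[C@H](C=C)[C@H](O[Si](C)(C)C(C)(C)C)[C@H]1CO1 | intermediate
9 | tert-butyl{(S)-[(2R,5S)-5-[(1S)-1-(benzyloxy)ethyl]-2,5-dihydrofuran-2-yl][(2R)-oxiran-2-yl]methoxy}dimethylsilane | C[C@H](OCc1ccccc1)[C@@H]1C=C[C@H]([C@H](O[Si](C)(C)C(C)(C)C)[C@H]2CO2)O1 | intermediate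
10 | (1S)-1-[(2S,5R)-5-{(S)-[(tert-butyldimethylsilyl)oxy][(2R)-oxiran-2-yl]methyl}oxolan-2-yl]ethan-1-ol | C[C@H](O)[C@@H]1CC[C@H]([C@H](O[Si](C)(C)C(C)(C)C)[C@H]2CO2)O1 | intermediate
11 | ethyl (5R,6R)-6-[(tert-butyldimethylsilyl)oxy]-5-hydroxy-6-[(2R,5S)-5-[(1S)-1-hydroxyethyl]oxolan-2-yl]hex-2-ynoate | C[C@H](O)[C@@H]1CC[C@H]([C@H](O[Si](C)(C)C(C)(C)C)[C@H](O)CC#CC(=O)OCC)O1 | intermediate
12 | ethyl (2Z,5R,6R)-6-[(tert-butyldimethylsilyl)oxy]-5-hydroxy-6-[(2R,5S)-5-[(1S)-1-hydroxyethyl]oxolan-2-yl]hex-2-enoate (not isolated) | C[C@H](O)[C@@H]1CC[C@H]([C@H](O[Si](C)(C)C(C)(C)C)[C@H](O)C/C=C\C(=O)OCC)O1 | intermediate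
13 | (6R)-6-{(S)-[(tert-butyldimethylsilyl)oxy][(2R,5S)-5-[(1S)-1-hydroxyethyl]oxolan-2-yl]methyl}-5,6-dihydro-2H-pyran-2-one | C[C@H](O)[C@@H]1CC[C@H]([C@H](O[Si](C)(C)C(C)(C)C)[C@H]2CC=CC(=O)O2)O1 | intermediate
14 | 4-[(tert-butyldimethylsilyl)oxy]benzaldehyde | O=Cc1ccc(O[Si](C)(C)C(C)(C)C)cc1 | starting material
15 | tert-butyl[4-(2,2-dibromoethenyl)phenoxy]dimethylsilane | BrC(Br)=Cc1ccc(O[Si](C)(C)C(C)(C)C)cc1 | intermediate
16 | lithium {4-[(tert-butyldimethylsilyl)oxy]phenyl}acetylide (not isolated) | [Li]C#Cc1ccc(O[Si](C)(C)C(C)(C)C)cc1 | intermediate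
17 | 3-{4-[(tert-butyldimethylsilyl)oxy]phenyl}prop-2-ynoic acid | OC(=O)C#Cc1ccc(O[Si](C)(C)C(C)(C)C)cc1 | intermediate
18 | (1S)-1-[(2S,5R)-5-{(S)-[(tert-butyldimethylsilyl)oxy][(2R)-6-oxo-3,6-dihydro-2H-pyran-2-yl]methyl}oxolan-2-yl]ethyl 3-{4-[(tert-butyldimethylsilyl)oxy]phenyl}prop-2-ynoate | C[C@H](OC(=O)C#Cc1ccc(O[Si](C)(C)C(C)(C)C)cc1)[C@@H]1CC[C@H]([C@H](O[Si](C)(C)C(C)(C)C)[C@H]2CC=CC(=O)O2)O1 | intermediate
19 | (1S)-1-[(2S,5R)-5-{(S)-[(tert-butyldimethylsilyl)oxy][(2R)-6-oxo-3,6-dihydro-2H-pyran-2-yl]methyl}oxolan-2-yl]ethyl (2Z)-3-{4-[(tert-butyldimethylsilyl)oxy]phenyl}prop-2-enoate | C[C@H](OC(=O)/C=C\c1ccc(O[Si](C)(C)C(C)(C)C)cc1)[C@@H]1CC[C@H]([C@H](O[Si](C)(C)C(C)(C)C)[C@H]2CC=CC(=O)O2)O1 | intermediate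
20 | (1S)-1-[(2S,5R)-5-{(S)-hydroxy[(2R)-6-oxo-3,6-dihydro-2H-pyran-2-yl]methyl}oxolan-2-yl]ethyl (2Z)-3-(4-hydroxyphenyl)prop-2-enoate | C[C@H](OC(=O)/C=C\c1ccc(O)cc1)[C@@H]1CC[C@H]([C@H](O)[C@H]2CC=CC(=O)O2)O1 | target

**Totals and risks**

Total step count: 14. Longest linear sequence: 12 (steps 1 to 9 and 12 to 14); steps 10 and 11 form the side branch to acid 17.

Steps most likely to fail:

1. Step 3. The alkoxide may attack the unsubstituted allyl terminus, the rhodium allyl may lose its stereochemical memory before capture, or the diol may be etherified twice. The fallback builds the second ether carbon by an auxiliary-controlled aldol instead of a C–O coupling and sets out from 2. Alkylation of 2 with bromoacetic acid (NaH, THF) should give 2-{[(3S,4S)-4-(benzyloxy)pent-1-en-3-yl]oxy}acetic acid F1. Activation with pivaloyl chloride and Et3N, then lithiated (4S)-4-benzyl-1,3-oxazolidin-2-one, should give (4S)-4-benzyl-3-(2-{[(3S,4S)-4-(benzyloxy)pent-1-en-3-yl]oxy}acetyl)-1,3-oxazolidin-2-one F2. An Evans syn aldol (Bu2BOTf, Et3N, CH2Cl2, −78 °C, acrolein) should set both new centres in (4S)-4-benzyl-3-[(2S,3R)-2-{[(3S,4S)-4-(benzyloxy)pent-1-en-3-yl]oxy}-3-hydroxypent-4-enoyl]-1,3-oxazolidin-2-one F3. LiBH4 should cleave the auxiliary to (2R,3R)-2-{[(3S,4S)-4-(benzyloxy)pent-1-en-3-yl]oxy}pent-4-ene-1,3-diol F4. Selective oxidation of the primary alcohol (TEMPO, PhI(OAc)2) should give (2S,3R)-2-{[(3S,4S)-4-(benzyloxy)pent-1-en-3-yl]oxy}-3-hydroxypent-4-enal F5. Wittig methylenation (Ph3P=CH2) returns to the route at 6.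

2. Step 7. On palladium the ring double bond may migrate towards the ring oxygen before it is saturated, which would erase the configuration at C2 or C5, or an allylic C–O bond or the oxirane may be hydrogenolysed during the slower debenzylation. The fallback separates the two events and sets out from 9. Metal-free diimide reduction (2-nitrobenzenesulfonohydrazide, Et3N, CH2Cl2, rt) cannot isomerise the alkene and should give tert-butyl{(S)-[(2R,5S)-5-[(1S)-1-(benzyloxy)ethyl]oxolan-2-yl][(2R)-oxiran-2-yl]methoxy}dimethylsilane F6. A short hydrogenolysis of the benzyl ether on this saturated compound (H2, Pd(OH)2/C, EtOAc) returns to the route at 10.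

3. Step 13. The cinnamate or the lactone alkene may be over-reduced, or the Z-alkene may drift to E on the catalyst. The fallback makes the Z-alkene by olefination instead of reduction and sets out from 13. Steglich esterification with (diphenoxyphosphoryl)acetic acid should give (1S)-1-[(2S,5R)-5-{(S)-[(tert-butyldimethylsilyl)oxy][(2R)-6-oxo-3,6-dihydro-2H-pyran-2-yl]methyl}oxolan-2-yl]ethyl 2-(diphenoxyphosphoryl)acetate F7. A Z-selective Horner–Wadsworth–Emmons reaction of this diaryl phosphonoacetate with aldehyde 14 (NaH, THF, −78 °C) returns to the route at 19.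

Further compounds
F1 | step 3 | 2-{[(3S,4S)-4-(benzyloxy)pent-1-en-3-yl]oxy}acetic acid | C[C@H](OCc1ccccc1)[C@H](C=C)OCC(=O)O
F2 | step 3 | (4S)-4-benzyl-3-(2-{[(3S,4S)-4-(benzyloxy)pent-1-en-3-yl]oxy}acetyl)-1,3-oxazolidin-2-one | C[C@H](OCc1ccccc1)[C@H](C=C)OCC(=O)N1[C@@H](Cc2ccccc2)COC1=O
F3 | step 3 | (4S)-4-benzyl-3-[(2S,3R)-2-{[(3S,4S)-4-(benzyloxy)pent-1-en-3-yl]oxy}-3-hydroxypent-4-enoyl]-1,3-oxazolidin-2-one | C[C@H](OCc1ccccc1)[C@H](C=C)O[C@H](C(=O)N1[C@@H](Cc2ccccc2)COC1=O)[C@H](O)C=C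
F4 | step 3 | (2R,3R)-2-{[(3S,4S)-4-(benzyloxy)pent-1-en-3-yl]oxy}pent-4-ene-1,3-diol | C[C@H](OCc1ccccc1)[C@H](C=C)O[C@H](CO)[C@H](O)C=C
F5 | step 3 | (2S,3R)-2-{[(3S,4S)-4-(benzyloxy)pent-1-en-3-yl]oxy}-3-hydroxypent-4-enal | C[C@H](OCc1ccccc1)[C@H](C=C)O[C@H](C=O)[C@H](O)C=C
F6 | step 7 | tert-butyl{(S)-[(2R,5S)-5-[(1S)-1-(benzyloxy)ethyl]oxolan-2-yl][(2R)-oxiran-2-yl]methoxy}dimethylsilane | C[C@H](OCc1ccccc1)[C@@H]1CC[C@H]([C@H](O[Si](C)(C)C(C)(C)C)[C@H]2CO2)O1
F7 | step 13 | (1S)-1-[(2S,5R)-5-{(S)-[(tert-butyldimethylsilyl)oxy][(2R)-6-oxo-3,6-dihydro-2H-pyran-2-yl]methyl}oxolan-2-yl]ethyl 2-(diphenoxyphosphoryl)acetate | C[C@H](OC(=O)CP(=O)(Oc1ccccc1)Oc1ccccc1)[C@@H]1CC[C@H]([C@H](O[Si](C)(C)C(C)(C)C)[C@H]2CC=CC(=O)O2)O1
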